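**Plan**

1. Retrosynthetic cuts, in order: the two ester C–O bonds; the C4–O bond (back to a Δ3-cyclopentene); the C4–C5 bond, which closes the cyclopentane C1–C2–C3–C4–C5 (alkenyllithium at C4 plus a C5,C6-oxirane); the C1–C2 bond ([2,3]-Wittig shift of a cycloheptadienyl propargyl ether); last the C8=C9 alkene of the cycloheptene (ring-closing metathesis).
2. Forward order: (Z)-trienol → cyclohepta-2,5-dienol (seven-membered ring first) → propargyl ether → [2,3]-shift (quaternary C1, carbinol C2, C3≡C4–iPr chain) → α-oxirane at C5/C6 → (Z)-alkenyl iodide → five-membered ring closed last → O4 by epoxidation/hydride → the two esters.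
3. Enabling feature: on the seven-membered ring, C4 (on C5) and O6 (on C6) are trans-vicinal and H5 is anti to the C1 methyl. This is the pattern left by an anti opening of a C5–C6 oxirane by C4, tethered through C2–C3 to C1. On the cyclopentane, O2 and O4 are cis-1,3, so O2 can steer both oxygen transfers.
4. Stereochemistry: one reagent-controlled carbinol (future C6) → suprafacial [2,3]-shift (C1, C2) → OH-directed epoxidation (oxirane face) → SN2 inversion (C5; C6 kept) → OH-directed epoxidation and hydride opening (C4).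
5. Helpers: the oxirane (carries O6, activates C5), the iodide, an acetal on O2 and a silyl ether on O6; all are converted or removed in steps 11–17.

Key step: step 11

Remark: locants C1–C10 and α/β follow the daucane skeleton (C1 = CH3-bearing ring-fusion carbon, C2 = angelate carbon, C4 = isopropyl carbinol, C5 = ring-fusion CH, C6 = aroyloxy carbon, C8 = vinylic CH3 carbon; β = face of the C1 methyl); the SMILES carry the absolute configuration.

**Route**

Step 1
Reactants: 1 but-2-ynal; 2 tributyl(2-methylallyl)stannane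
Product: 3 (4S)-6-methylhept-6-en-2-yn-4-ol
Conditions: (S)-BINOL (10 mol%), Ti(OiPr)4 (10 mol%), 4 Å MS, CH2Cl2, −20 °C; aq. NaHCO3
Reagents that add atoms: none
Why: Keck-type catalytic asymmetric methallylation of an aldehyde; the BINOL–titanium Lewis acid should expose one aldehyde face and so set the only reagent-controlled stereocentre (future C6) as S.

Step 2
Reactants: 3 (4S)-6-methylhept-6-en-2-yn-4-ol
Product: 5 (2Z,4S)-2-iodo-6-methylhepta-2,6-dien-4-ol, via cyclic alkenylalanate 4 (not isolated)
Conditions: Red-Al, THF, 0 °C to rt; then I2, −78 to 0 °C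
Reagents that add atoms: iodine, II
Why: alkoxide-directed trans-hydroalumination of a propargylic alcohol and iodinolysis of the five-membered alanate; hydride goes to the carbinol-side alkyne carbon and iodine ends cis to the carbinol carbon, which fixes the Z geometry needed for the ring alkene.

Step 3
Reactants: 5 (2Z,4S)-2-iodo-6-methylhepta-2,6-dien-4-ol; 6 allyltributylstannane
Product: 7 (4S,5Z)-2,6-dimethylnona-1,5,8-trien-4-ol
Conditions: Pd2(dba)3 (2.5 mol%), AsPh3 (10 mol%), NMP, 40 °C
Reagents that add atoms: none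
Why: Stille coupling of an alkenyl iodide with retention of alkene geometry, so the allyl group stands cis to the carbinol carbon.

Step 4
Reactants: 7 (4S,5Z)-2,6-dimethylnona-1,5,8-trien-4-ol
Product: 8 (1S)-3,6-dimethylcyclohepta-2,5-dien-1-ol
Conditions: Grubbs II (5 mol%), CH2Cl2 (5 mM), 40 °C
Reagents that add atoms: none
Why: ring-closing metathesis of the allyl and methallyl termini forms the seven-membered ring with its trisubstituted C8=C9 alkene; the Z alkene holds the two chains cis, and no other ring size is open to the triene.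

Step 5
Reactants: 9 4-methylpent-2-yn-1-ol
Product: 10 1-bromo-4-methylpent-2-yne
Conditions: PBr3, pyridine (cat.), Et2O, 0 °C
Reagents that add atoms: phosphorus tribromide, BrP(Br)Br
Why: standard conversion of a primary propargylic alcohol into the bromide by SN2 on the phosphite ester.

Step 6
Reactants: 8 (1S)-3,6-dimethylcyclohepta-2,5-dien-1-ol; 10 1-bromo-4-methylpent-2-yne
Product: 11 (6S)-1,4-dimethyl-6-[(4-methylpent-2-yn-1-yl)oxy]cyclohepta-1,4-diene
Conditions: NaH, THF–DMF, 0 °C; then 10, Bu4NI (cat.), rt
Reagents that add atoms: none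
Why: Williamson ether synthesis with a reactive propargylic bromide; the carbinol centre is not touched.

Step 7
Reactants: 11 (6S)-1,4-dimethyl-6-[(4-methylpent-2-yn-1-yl)oxy]cyclohepta-1,4-diene
Product: 13 (1S)-1-[(1R)-1,5-dimethylcyclohepta-2,5-dien-1-yl]-4-methylpent-2-yn-1-ol, via α-lithiated propargylic ether 12 (not isolated)
Conditions: n-BuLi, THF, −78 to −40 °C; H2O
Reagents that add atoms: none
Why: [2,3]-Wittig rearrangement; the propargylic carbanion adds suprafacially to the methyl-bearing alkene terminus on the face that carried the ether oxygen, so the C6 configuration is handed to the new quaternary C1, and the alkynyl group pseudo-equatorial in the five-membered envelope transition state should give the (1S)-carbinol (future C2).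

Step 8
Reactants: 13 (1S)-1-[(1R)-1,5-dimethylcyclohepta-2,5-dien-1-yl]-4-methylpent-2-yn-1-ol
Product: 14 1-(3,6-dimethyl-8-oxabicyclo[5.1.0]oct-3-en-6-yl)-4-methylpent-2-yn-1-ol (5α,6α-epoxide of 13; oxirane on the ring face of the carbinol side chain)
Conditions: VO(acac)2 (5 mol%), t-BuOOH, CH2Cl2, 0 °C to rt
Reagents that add atoms: tert-butyl hydroperoxide, CC(C)(C)OO
Why: vanadium-catalysed hydroxyl-directed epoxidation of a homoallylic alcohol; oxygen is delivered within the vanadate ester of the C2 hydroxyl and can reach the C5=C6 alkene only on the face of the side chain (α), while the alkyne is inert and the C8=C9 alkene is one carbon further away.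

Step 9
Reactants: 14 5α,6α-epoxy alkynol
Product: 16 (Z)-1-(3,6-dimethyl-8-oxabicyclo[5.1.0]oct-3-en-6-yl)-3-iodo-4-methylpent-2-en-1-ol (iodine cis to the carbinol carbon; centres as in 14), via cyclic alkenylalanate 15 (not isolated)
Conditions: Red-Al (1.1 equiv), Et2O, −20 to 0 °C; then I2, −78 °C
Reagents that add atoms: iodine, II
Why: alkoxide-directed trans-hydroalumination and iodinolysis as in step 2; the hydride is held on the C2 oxygen and cannot reach the back side of the syn oxirane, and the iodine ends on C4 cis to C2, the geometry that the ring closure needs.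

Step 10
Reactants: 16 (Z)-alkenyl iodide epoxy alcohol
Product: 17 2-methoxyprop-2-yl ether of 16
Conditions: 2-methoxypropene, PPTS (cat.), CH2Cl2, 0 °C
Reagents that add atoms: 2-methoxypropene, COC(C)=C
Why: acid-catalysed addition of the alcohol to the enol ether gives a base-stable mixed acetal under conditions mild enough for the oxirane; an acetal is used because a silyl group on O2 would migrate to the neighbouring alkenyllithium carbon.

Step 11
Reactants: 17 2-methoxyprop-2-yl ether of the (Z)-alkenyl iodide epoxide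
Product: 20 2β-[(2-methoxypropan-2-yl)oxy]-6α-(triethylsilyloxy)dauca-3,8-diene (trans-fused; 1β-CH3; 5α-H), via (Z)-alkenyllithium 18 (not isolated), via lithium alkoxide 19 (not isolated)
Conditions: t-BuLi (2.1 equiv), Et2O–pentane, −78 °C, then to 0 °C; Et3SiCl, THF, −78 °C to rt
Reagents that add atoms: chlorotriethylsilane, CC[Si](Cl)(CC)CC
Why: iodine–lithium exchange gives the configurationally stable (Z)-alkenyllithium 18, whose sp2 carbanion (future C4, lithium cis to C2) displaces the oxirane oxygen at C5 in an intramolecular SN2 reaction, and the C6 alkoxide 19 is silylated in the same flask. The closest known reaction type is the halogen–metal-exchange-initiated cyclisation of iodo epoxides (Parham-type anionic cyclisation onto an oxirane). The ring C1–C2–C3=C4–C5 closes in the 5-exo-tet mode, the breaking C5–O bond lying outside the new ring. C5 is set by inversion at the α-oxirane carbon, which puts C4 on the β face and H5 on the α face (trans ring fusion, H5 anti to the C1 methyl), while C6 keeps its α oxygen, so C4 and O6 end trans as in the target. The step needs attack at C5 and not at C6, and substitution rather than proton abstraction or silyl migration: the short tether disfavours the bridged 6-endo path, two equivalents of t-BuLi at −78 °C leave no free base, and the acetal on O2 excludes a 1,4 O-to-C shift.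

Step 12
Reactants: 20 2β-O-acetal 6α-O-silyl diene
Product: 21 6α-(triethylsilyloxy)dauca-3,8-dien-2β-ol
Conditions: PPTS (cat.), MeOH, 0 °C
Reagents that add atoms: none
Why: acid-catalysed transacetalisation with methanol removes the very labile 2-methoxyprop-2-yl group much faster than the secondary triethylsilyl ether is cleaved.

Step 13
Reactants: 21 6α-(triethylsilyloxy)dauca-3,8-dien-2β-ol
Product: 22 3β,4β-epoxy-6α-(triethylsilyloxy)dauc-8-en-2β-ol
Conditions: VO(acac)2 (5 mol%), t-BuOOH, CH2Cl2, 0 °C
Reagents that add atoms: tert-butyl hydroperoxide, CC(C)(C)OO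
Why: vanadium-catalysed epoxidation of a cyclic allylic alcohol, much faster than at the isolated C8=C9 alkene; oxygen enters syn to the 2β-hydroxyl, which places the new C4–O bond on the β face, cis to O2.

Step 14
Reactants: 22 3β,4β-epoxy-6α-(triethylsilyloxy)dauc-8-en-2β-ol
Product: 23 6α-(triethylsilyloxy)dauc-8-ene-2β,4β-diol
Conditions: LiBHEt3, THF, 0 °C to rt; H2O
Reagents that add atoms: none
Why: SN2 opening of the trisubstituted oxirane by hydride at the secondary C3, anti to the oxygen, leaves the oxygen on the fully substituted C4 and gives the 4β tertiary alcohol with the isopropyl group α.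

Step 15
Reactants: 23 6α-(triethylsilyloxy)dauc-8-ene-2β,4β-diol; 24 angelic acid ((Z)-2-methylbut-2-enoic acid)
Product: 26 2β-angeloyloxy-6α-(triethylsilyloxy)dauc-8-en-4β-ol, via mixed anhydride 25 (not isolated)
Conditions: 2,4,6-trichlorobenzoyl chloride, Et3N, toluene, rt; then 23, 80 °C
Reagents that add atoms: none
Why: Yamaguchi-type esterification through the mixed anhydride, a protocol suited to transfer the angeloyl group to hindered alcohols without Z-to-E isomerisation; only the secondary C2 hydroxyl can react, since the C4 hydroxyl is tertiary and O6 is silylated.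

Step 16
Reactants: 26 2β-angeloyloxy-6α-(triethylsilyloxy)dauc-8-en-4β-ol
Product: 27 2β-angeloyloxydauc-8-ene-4β,6α-diol
Conditions: HF·pyridine, pyridine, THF, 0 °C to rt
Reagents that add atoms: none
Why: fluoride cleavage of the triethylsilyl ether under buffered conditions that should leave the angelate and the tertiary alcohol alone.

Step 17
Reactants: 27 2β-angeloyloxydauc-8-ene-4β,6α-diol; 28 4-acetoxybenzoyl chloride
Product: 30 2β-angeloyloxy-6α-(4-hydroxybenzoyloxy)dauc-8-en-4β-ol (CNP0188626.1), via aryl acetate 29 (not isolated)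
Conditions: Et3N, DMAP (cat.), CH2Cl2, 0 °C to rt; then pyrrolidine, 0 °C
Reagents that add atoms: none
Why: DMAP-catalysed acylation of the only remaining secondary hydroxyl (C6), then aminolysis of the phenolic acetate, which is far more electrophilic than the two alkyl esters, should free the phenol of the target.

**Compound list**

1 | but-2-ynal | CC#CC=O | starting material
2 | tributyl(2-methylallyl)stannane | CC(=C)C[Sn](CCCC)(CCCC)CCCC | starting material
3 | (4S)-6-methylhept-6-en-2-yn-4-ol | CC#C[C@@H](O)CC(C)=C | intermediate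
4 | cyclic alkenylalanate of 3 (sodium salt; O–Al–C=C–C five-membered ring, Al on the methyl-bearing carbon) | COCCO[Al-]1(OCCOC)O[C@@H](CC(C)=C)C=C1C.[Na+] | intermediate
5 | (2Z,4S)-2-iodo-6-methylhepta-2,6-dien-4-ol | C/C(I)=C/[C@@H](O)CC(C)=C | intermediate
6 | allyltributylstannane | C=CC[Sn](CCCC)(CCCC)CCCC | starting material
7 | (4S,5Z)-2,6-dimethylnona-1,5,8-trien-4-ol | C=CC/C(C)=C\[C@@H](O)CC(C)=C | intermediate
8 | (1S)-3,6-dimethylcyclohepta-2,5-dien-1-ol | O[C@@H]1C=C(C)CC=C(C)C1 | intermediate
9 | 4-methylpent-2-yn-1-ol | CC(C)C#CCO | starting material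
10 | 1-bromo-4-methylpent-2-yne | CC(C)C#CCBr | intermediate
11 | (6S)-1,4-dimethyl-6-[(4-methylpent-2-yn-1-yl)oxy]cyclohepta-1,4-diene | CC(C)C#CCO[C@@H]1C=C(C)CC=C(C)C1 | intermediate
12 | α-lithiated propargylic ether of 11 (Li on the O–CH carbon next to the alkyne) | CC(C)C#CC([Li])O[C@@H]1C=C(C)CC=C(C)C1 | intermediate
13 | (1S)-1-[(1R)-1,5-dimethylcyclohepta-2,5-dien-1-yl]-4-methylpent-2-yn-1-ol | CC(C)C#C[C@@H](O)[C@@]1(C)C=CCC(C)=CC1 | intermediate
14 | 1-(3,6-dimethyl-8-oxabicyclo[5.1.0]oct-3-en-6-yl)-4-methylpent-2-yn-1-ol (5α,6α-epoxide of 13; oxirane cis to the carbinol side chain) | CC(C)C#C[C@@H](O)[C@@]1(C)[C@H]2O[C@H]2CC(C)=CC1 | intermediate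
15 | cyclic alkenylalanate of 14 (sodium salt; Al on the isopropyl-bearing carbon, cis to the carbinol carbon) | COCCO[Al-]1(OCCOC)O[C@@H]([C@@]2(C)[C@H]3O[C@H]3CC(C)=CC2)C=C1C(C)C.[Na+] | intermediate
16 | (Z)-1-(3,6-dimethyl-8-oxabicyclo[5.1.0]oct-3-en-6-yl)-3-iodo-4-methylpent-2-en-1-ol (iodine cis to the carbinol carbon; centres as in 14) | CC(C)/C(I)=C/[C@@H](O)[C@@]1(C)[C@H]2O[C@H]2CC(C)=CC1 | intermediate
17 | 2-methoxyprop-2-yl ether of 16 | CC(C)/C(I)=C/[C@@H](OC(C)(C)OC)[C@@]1(C)[C@H]2O[C@H]2CC(C)=CC1 | intermediate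
18 | (Z)-alkenyllithium from 17 (Li in place of I) | CC(C)/C([Li])=C/[C@@H](OC(C)(C)OC)[C@@]1(C)[C@H]2O[C@H]2CC(C)=CC1 | intermediate
19 | lithium 6α-alkoxide of 2β-[(2-methoxypropan-2-yl)oxy]dauca-3,8-diene | COC(C)(C)O[C@@H]1C=C(C(C)C)[C@@H]2[C@@H](O[Li])CC(C)=CC[C@]21C | intermediate
20 | 2β-[(2-methoxypropan-2-yl)oxy]-6α-(triethylsilyloxy)dauca-3,8-diene | COC(C)(C)O[C@@H]1C=C(C(C)C)[C@@H]2[C@@H](O[Si](CC)(CC)CC)CC(C)=CC[C@]21C | intermediate
21 | 6α-(triethylsilyloxy)dauca-3,8-dien-2β-ol | O[C@@H]1C=C(C(C)C)[C@@H]2[C@@H](O[Si](CC)(CC)CC)CC(C)=CC[C@]21C | intermediate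
22 | 3β,4β-epoxy-6α-(triethylsilyloxy)dauc-8-en-2β-ol | O[C@@H]1[C@@H]3O[C@]3(C(C)C)[C@@H]2[C@@H](O[Si](CC)(CC)CC)CC(C)=CC[C@]21C | intermediate
23 | 6α-(triethylsilyloxy)dauc-8-ene-2β,4β-diol | O[C@@H]1C[C@@](O)(C(C)C)[C@@H]2[C@@H](O[Si](CC)(CC)CC)CC(C)=CC[C@]21C | intermediate
24 | angelic acid ((Z)-2-methylbut-2-enoic acid) | C/C=C(/C)C(=O)O | starting material
25 | (Z)-2-methylbut-2-enoic 2,4,6-trichlorobenzoic anhydride | C/C=C(/C)C(=O)OC(=O)c1c(Cl)cc(Cl)cc1Cl | intermediate
26 | 2β-angeloyloxy-6α-(triethylsilyloxy)dauc-8-en-4β-ol | C/C=C(/C)C(=O)O[C@@H]1C[C@@](O)(C(C)C)[C@@H]2[C@@H](O[Si](CC)(CC)CC)CC(C)=CC[C@]21C | intermediate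
27 | 2β-angeloyloxydauc-8-ene-4β,6α-diol | C/C=C(/C)C(=O)O[C@@H]1C[C@@](O)(C(C)C)[C@@H]2[C@@H](O)CC(C)=CC[C@]21C | intermediate
28 | 4-acetoxybenzoyl chloride | CC(=O)Oc1ccc(cc1)C(Cl)=O | starting material
29 | 6α-(4-acetoxybenzoyloxy)-2β-angeloyloxydauc-8-en-4β-ol | C/C=C(/C)C(=O)O[C@@H]1C[C@@](O)(C(C)C)[C@@H]2[C@@H](OC(=O)c3ccc(OC(C)=O)cc3)CC(C)=CC[C@]21C | intermediate
30 | 2β-angeloyloxy-6α-(4-hydroxybenzoyloxy)dauc-8-en-4β-ol (CNP0188626.1) | C/C=C(/C)C(=O)O[C@@H]1C[C@@](O)(C(C)C)[C@@H]2[C@@H](OC(=O)c3ccc(O)cc3)CC(C)=CC[C@]21C | target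

**Step count and risks**

Total step count: 17. Longest linear sequence: 16 steps (steps 1–4 and 6–17; step 5 makes the bromide used in step 6).

Steps most likely to fail:

Step 11 (ring closure). Proton transfer to the alkenyllithium, or base-induced isomerisation of the oxirane to an allylic alkoxide, may outrun substitution at the hindered C5. The fallback reverses the roles, with C5 as a radical and C4 as the acceptor, and sets out from 14. Ruthenium-catalysed trans-hydrosilylation of the alkyne ([Cp*Ru(MeCN)3]PF6, BnMe2SiH; silicon distal to the hydroxyl) and Tamao–Fleming oxidation should give the β-hydroxy isopropyl ketone F1. 2-Methoxypropene/PPTS gives its 2-methoxyprop-2-yl ether F2. Cp2TiCl (from Cp2TiCl2 and Zn, THF) opens the oxirane at the more hindered C5–O bond, and the C5 radical should add 5-exo to the C4 ketone, anti to the bulky titanoxy group on C6, to give the 2β-O-acetal dauc-8-ene-4β,6α-diol F3 with the isopropyl carbinol already in place. TESCl/imidazole silylates the secondary C6 hydroxyl to give the silyl ether F4, and PPTS/MeOH removes the acetal, which returns to 23. Face selectivity at C5 and C4 is less secure in this radical closure than in the SN2 closure, so it is held in reserve.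

Step 8 (directed epoxidation). Oxygen may be transferred to the wrong alkene (C8=C9 is more electron-rich and still within reach of the same hydroxyl), or the propargylic alcohol may be oxidised. The fallback replaces metal-oxo transfer by an electrophilic cyclisation with an internal oxygen nucleophile and sets out from 13. n-BuLi then Boc2O gives the tert-butyl carbonate F5. Iodine in MeCN at −20 °C should close the six-membered cyclic iodocarbonate F6 onto C5=C6 only (carbonate oxygen on C5 cis to the side chain, iodine on C6 trans). K2CO3 in MeOH cleaves the carbonate, and the C5 alkoxide displaces iodide to give the same α-oxirane 14.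

Step 7 ([2,3]-Wittig shift). Poor facial discrimination at the carbanion carbon would give a mixture of C2 epimers. The fallback sets C2 by reagent control instead of by the sigmatropic transition state and sets out from the epimer mixture of 13. Dess–Martin oxidation gives the ynone F7. CBS reduction ((S)-Me-CBS, catecholborane, −78 °C), which treats the alkyne as the small group, should return (1S)-13 without touching the quaternary centre.

**Further compounds**

F1 | step 11 | 1-hydroxy-1-(3,6-dimethyl-8-oxabicyclo[5.1.0]oct-3-en-6-yl)-4-methylpentan-3-one (centres as in 14) | CC(C)C(=O)C[C@@H](O)[C@@]1(C)[C@H]2O[C@H]2CC(C)=CC1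
F2 | step 11 | 2-methoxyprop-2-yl ether of F1 | CC(C)C(=O)C[C@@H](OC(C)(C)OC)[C@@]1(C)[C@H]2O[C@H]2CC(C)=CC1
F3 | step 11 | 2β-[(2-methoxypropan-2-yl)oxy]dauc-8-ene-4β,6α-diol | COC(C)(C)O[C@@H]1C[C@@](O)(C(C)C)[C@@H]2[C@@H](O)CC(C)=CC[C@]21C
F4 | step 11 | 2β-[(2-methoxypropan-2-yl)oxy]-6α-(triethylsilyloxy)dauc-8-en-4β-ol | COC(C)(C)O[C@@H]1C[C@@](O)(C(C)C)[C@@H]2[C@@H](O[Si](CC)(CC)CC)CC(C)=CC[C@]21C
F5 | step 8 | tert-butyl carbonate of 13 | CC(C)C#C[C@@H](OC(=O)OC(C)(C)C)[C@@]1(C)C=CCC(C)=CC1
F6 | step 8 | cyclic iodocarbonate of 13 (six-membered carbonate bridging O2 and C5; iodine on C6 trans to the carbonate oxygen) | CC(C)C#C[C@H]1OC(=O)O[C@H]2[C@H](I)CC(C)=CC[C@@]12C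
F7 | step 7 | 1-[(1R)-1,5-dimethylcyclohepta-2,5-dien-1-yl]-4-methylpent-2-yn-1-one | CC(C)C#CC(=O)[C@@]1(C)C=CCC(C)=CC1
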